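(The numbers of this flask were drawn at random within sensible limits; no experiment stands behind them.)

Marta, you asked for a quick number, and your hunch is that more partner simply buys more target, so here is what I would commit to.

common to all: substrate 0.016 M; time 20 h
- autumn: partner 0.00200 M
- winter: partner 0.00400 M
- dawn: partner 0.00800 M
- midnight: partner 0.0200 M
- spring: partner 0.0400 M

    substrate + 2 partner → side product A (k1 = 780 M⁻² h⁻¹)
    partner + target ⇌ idle adduct, settled at all times (K2 = 320 M⁻¹)
    substrate + target → side product B (k3 = 1.9 M⁻¹ h⁻¹)
    substrate + partner → target (k4 = 41 M⁻¹ h⁻¹)

1. amount of target at the end, in percent of the substrate charged for autumn, winter, dawn, midnight, spring, in this order
2. the shape of the row from first to last (rises, then falls / falls, then rises / rises all the way / falls all the way / hardly changes)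

- percent here means substrate units held: one side product B counts as two
- what is said of target includes idle adduct
- a step written with two of one species runs at k times the square of its concentration and takes two of it each time
- "hardly changes" means that all values lie within two and a half points (for a concentration: within two and a half percent of the largest)
- run time (autumn): 20 h

Count lifetimes, as you would on any first-order decay. In autumn c(substrate) at 0.016 M stands above c(partner) at 0.00200 M, so partner is the limiting reagent. With substrate held at its charge, partner decays pseudo-first-order with lifetime 1.52 h, which is shorter than the run of 20 h.

Side product A costs little here: at the charge, its step runs at 0.0380 of the rate of the step to target. So partner's charge is worth 12.5% of the substrate charged in target; call that the early share.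

But target is not an end product: substrate turns it into side product B. With c(substrate) near 0.0140 M, target's lifetime is 37.6 h. The quantity to carry is the lifetime count, the hours target stands exposed after partner's lifetime divided by target's lifetime: 0.491. The early share times exp(−count) gives 0.0765 of the substrate charged for autumn.

I leave out the idle adduct and would not stretch the count upward. At the top another comparison takes over. At the charge, the share of substrate going to target rather than side product A is 72.4% at midnight but 56.8% in spring. So I expect your hunch to hold at low charge, and for the row from autumn's count to these two shares I commit to this shape: rises, then falls.

The forecast reads 7.7%, 16.6%, 34.5%, 70.5% and 68%, shape rises, then falls, with target at low partner “slowly eaten by substrate over the long run”.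

The simulation gives 7.67%, 16.2%, 34.3%, 71.7% and 68.5%, shape rises, then falls.

In autumn the step to target used substrate 22 times as fast as the step to side product B at 1.21 h, but 0.0080 times as fast at 20.0 h, with partner at 0.023% of its charge. Read back from 7.67%, autumn's target stands 0.488 lifetimes below its early share, against my count of 0.491. In winter the same count is 0.421, which gives 0.164 of the substrate charged, and the flask holds 16.2%.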